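## Structural features

The target is a eudesmane: two cyclohexane rings (ring A = C1–C5, C10; ring B = C5–C10) fused trans along C5–C10, with 5α-H and a 10β-methyl group. It has six stereocentres, five of them contiguous (C3–C4–C5–C6–C7), and the sixth, C10, is quaternary and next to C5. The 3α- and 4β-hydroxyl groups form a trans-diaxial glycol whose tertiary carbon C4 also carries an equatorial 4α-methyl group. The 6β-benzoyloxy group is axial as well, so that 4β-OH, 6β-OBz and the 10β-methyl group are mutually 1,3-diaxial on the β face, while the C7 isopropyl group is equatorial (β). The fragile points are the benzoate (hydroxide, strong hydride, acyl shift to the syn-axial O4) and the tertiary carbinol (elimination under acid). The real difficulty is the crowded β face, the absolute configuration of quaternary C10, and the need to acylate only the C6 oxygen. The key step exploits two patterns: ring B (oxygen at C6, isopropyl at C7, methyl at C10, plus a removable oxygen at C9) is a 2-isopropyl-5-methyl-1,4-benzoquinone, and C1–C4 with the C15 methyl and the C3 oxygen form a 3-oxygenated penta-1,3-diene that can close ring A on the C5=C10 bond.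

## Logic of the disconnections

20 ⇒ 18 (through 19): the C3–O and C4–O bonds are cut. A trans-diaxial glycol is the signature of anti addition of two oxygens across C3=C4, so two stereocentres and two hydroxyl groups disappear. The forward step needs α-face epoxidation, diaxial opening at the tertiary carbon and a benzoate that stays on O6.

18 ⇒ 16 ⇒ 15 (through 17): the C3=C4 alkene is traced to a C3 alcohol and then to a C3 ketone, because a C3 carbonyl is what the cycloaddition delivers in masked form. The forward demand is an axial 3α-alcohol and an elimination that runs toward C4 and not toward C2.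

15 ⇒ 14 ⇒ 12 ⇒ 11: the C3 ketone is re-masked as its silyl enol ether, the ester C–O bond is cut (releasing 13), and the C6–H bond is cut back to a C6 ketone. This leaves one carbonyl in ring B that controls both C5 and C7. The forward steps need α-face hydride delivery and acylation of a hindered axial alcohol.

11 ⇒ 10: the C7–H and C8–H bonds are removed to give a conjugated enone. C7 then becomes trigonal, and in the forward direction it is set by hydrogenation anti to the angular methyl group and not by an equilibrium.

10 ⇒ 9 ⇒ 8 ⇒ 6 (through 7): the trans ring fusion is traced to the cis-fused ketone by epimerisation at C5. The C9 methylene is traced to an enol triflate and then to a C9 ketone. The demand is to tell the two ring B ketones apart; this is possible because only C9 has a methylene α-position (C8).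

6 ⇒ 5: the C7=C8 bond is reinstated to give the ene-1,4-dione, which is the direct cycloadduct.

5 ⇒ 3 + 4: the C1–C10 and C4–C5 bonds are cut (retro-[4+2]). This is the largest gain in simplicity, since all fifteen skeletal carbons and the C6 oxygen come from two small achiral partners. The forward step must control the reacting alkene of 4, the orientation of 3 and the face of 4.

3 ⇒ 1 + 2: the O–Si bond is cut. The forward step must give the Z enol ether.

## Other disconnections considered

Alternative 1: The cut removes the C10–C14 and C5–C6 bonds and leaves C7=C8 to a later ring-closing metathesis. In the forward key step Cu(OTf)2 A1 with a chiral phosphoramidite ligand would catalyse the 1,4-addition of trimethylaluminium A2 to 3-allylcyclohex-2-en-1-one A3. The aluminium enolate would then add through C5 to 2-isopropylacrolein A4 to give aldol adduct A5, and metathesis of its two alkene arms would close ring B as hydroxy enone A6.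
- In its favour: asymmetric formation of a quaternary centre by conjugate addition to a 3-substituted cyclohexenone is well established, and the C6 oxygen arrives with the correct configuration on paper.
- Better than the chosen plan: the C4 ketone of A6 would let the C15 methyl and the 3,4-alkene be introduced regiospecifically (enolisation toward C3, then methyl cross-coupling), whereas the chosen plan relies on an elimination of uncertain orientation. The sequence would also reach 18 in fewer steps.
- Against it: three stereocentres hang on one tandem event. The enolate must distinguish methyl from allyl on the neighbouring quaternary carbon, and the aldol must give one C6 epimer with an α-branched enal. A5 is a β-hydroxy ketone prone to retro-aldol cleavage and dehydration.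
- Comparison: the chosen plan forms the quaternary centre and ring A in one catalytic cycloaddition whose relative configuration is fixed by suprafacial addition. It then pays for this with more functional-group adjustment.

Alternative 2: The cut removes C5–C10 and C1–C2, so both rings form at once. Under Me2AlCl A7 the trisubstituted (E)-enal of triene A8 would add to its own diene in an endo intramolecular Diels–Alder reaction to give the trans-fused aldehyde A9.
- In its favour: the 6β-oxygen and the 7β-isopropyl group are set beforehand by an anti-aldol reaction, so no ketone reduction or epimerisation is needed in ring B. On this point it is better than the chosen plan.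
- Also better than the chosen plan: the 3,4-alkene with its methyl group is formed in the cycloaddition itself, without any elimination.
- Against it: the formyl group that activates the dienophile ends on C1, which carries only hydrogen in the target, so it has to be excised (for example by Tsuji–Wilkinson decarbonylation). A β,β-disubstituted enal that must form a quaternary carbon is a slow dienophile. The facial bias has to come from one allylic silyloxy stereocentre, and the acyclic triene needs a long linear assembly.
- Comparison: on structure this plan is the more direct for ring A. On mechanism both rely on a Lewis-acid-promoted [4+2]. On step economy the chosen plan is expected to be equal or shorter, because its two partners are one step from commercial materials.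

Alternative 3: The cut removes the C6–C7 bond. Under ZnBr2 A10 the aldehyde of A11 would undergo a carbonyl-ene reaction with the trisubstituted alkene of its side chain, closing ring B to give dienol A12.
- In its favour: this is a mild, atom-economical ring closure through a well-understood chair transition state, which fixes C7 and leaves the 3,4-alkene already in place. On the reliability of the key step and on the ring A alkene it is the equal or the better of the chosen plan.
- Against it: the all-equatorial outcome places the C6 hydroxyl α, the epimer of what the target needs. C6 would have to be inverted by oxidation and α-face reduction, or by a Mitsunobu esterification at a very hindered carbinol. The 11,12-alkene must also be hydrogenated in the presence of the 3,4-alkene.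
- Comparison: the key step does not address the vicinal C10/C5 pair of A11, which is the real problem and would need its own asymmetric chemistry. The chosen plan solves C10 in the ring-forming step. Overall step counts are expected to be similar.

Key step: step 2

Remark: eudesmane numbering is used (C14 = methyl on C10, C15 = methyl on C4); β is the face of the C10 methyl group, α the opposite face.
Assumption: the (R)-configured oxazaborolidinium catalyst is taken to give the enantiomeric series drawn for 5; if the sense of induction is the opposite, the (S)-catalyst is used and nothing else changes.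

## Route

Step 1
Reactants: 1 pent-1-en-3-one; 2 triisopropylsilyl trifluoromethanesulfonate
Product: 3 (Z)-3-(triisopropylsilyloxy)penta-1,3-diene
Conditions: Et3N, CH2Cl2, 0 °C → rt
Reagents that add atoms: triisopropylsilyl trifluoromethanesulfonate, CC(C)[Si](OS(=O)(=O)C(F)(F)F)(C(C)C)C(C)C
Why: Soft enolisation: O-silylation of the enone gives a silyloxocarbenium ion that Et3N deprotonates at the ethyl CH2; the Z enol ether (methyl anti to the vinyl group) is the less strained and expected major isomer. Any E isomer cannot reach the s-cis conformation easily and should be a spectator in step 2.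

Step 2
Reactants: 4 thymoquinone; 3 (Z)-3-(triisopropylsilyloxy)penta-1,3-diene
Product: 5 cis-fused endo adduct, 3-(triisopropylsilyloxy)-4βH,5βH-eudesma-2,7-diene-6,9-dione
Conditions: (R)-1-(2-methylphenyl)-3,3-diphenyltetrahydro-1H,3H-pyrrolo[1,2-c][1,3,2]oxazaborole (20 mol%), HNTf2 (18 mol%), CH2Cl2, −78 → −40 °C
Reagents that add atoms: none
Why: Concerted but asynchronous endo [4+2] cycloaddition of the Lewis-acid-bound quinone; the closest known reaction type is the enantioselective oxazaborolidinium-catalysed Diels–Alder reaction of alkylated 1,4-benzoquinones with 2-silyloxydienes. The cationic boron is expected to bind the C9 carbonyl on its open lone pair (anti to the C10 methyl), which makes C5 the electrophilic β-carbon of the C10=C5 enone; the enol-ether terminus C4, the more nucleophilic and more hindered end of 3, leads the bonding to this unsubstituted carbon and the CH2 terminus C1 closes on C10. Ring A is closed as the six-membered cycloadduct ring by suprafacial addition on both partners, hence the cis fusion. C10 is set by the catalyst, whose aryl group should cover one face of the bound enone; C5 follows from suprafacial addition (H cis to the C10 methyl, corrected in step 6); C4 follows from the Z geometry of 3 and the endo rule (methyl α, cis to C6). Site selectivity for the methyl- over the isopropyl-bearing alkene rests on the larger isopropyl group at the carbon that would become quaternary. The reverse orientation would need the secondary carbon C4 to bond to the methyl-bearing C10, which is sterically penalised; it can, however, be the preferred mode for unsubstituted 2-silyloxybutadiene, so orientation is the main uncertainty of the route.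

Step 3
Reactants: 5 cis-fused endo adduct
Product: 6 3-(triisopropylsilyloxy)-4βH,5βH-eudesm-2-ene-6,9-dione (C7 epimers)
Conditions: Zn dust, AcOH, THF, 0 °C → rt
Reagents that add atoms: none
Why: Dissolving-metal reduction of an ene-1,4-dione: electron transfer to the doubly activated C7=C8 bond and ketonisation of the bis-enol; the isolated, bulky silyl enol ether should not be touched and the cis fusion is kept. The C7 configuration is not controlled and does not matter, since C7 becomes trigonal again in step 6.

Step 4
Reactants: 6 3-(triisopropylsilyloxy)-4βH,5βH-eudesm-2-ene-6,9-dione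
Product: 8 6-oxo-3-(triisopropylsilyloxy)-4βH,5βH-eudesma-2,8-dien-9-yl trifluoromethanesulfonate, via potassium 8-en-9-olate 7 (not isolated)
Conditions: KN(SiMe3)2 (1.05 equiv), THF, −78 °C; then N-(5-chloropyridin-2-yl)bis(trifluoromethanesulfonyl)imide, −78 °C
Reagents that add atoms: potassium bis(trimethylsilyl)amide, C[Si](C)(C)[N-][Si](C)(C)C.[K+] (potassium of 7); N-(5-chloropyridin-2-yl)bis(trifluoromethanesulfonyl)imide, O=S(=O)(N(c1ccc(Cl)cn1)S(=O)(=O)C(F)(F)F)C(F)(F)F
Why: Kinetic enolate formation and O-sulfonylation: the amide base should take the only methylene α-hydrogens (C8, next to C9) in preference to the two hindered methine α-hydrogens of the C6 ketone (C5, C7), and the enolate is trapped on oxygen. This is the step that tells the two ring B carbonyls apart.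

Step 5
Reactants: 8 enol triflate
Product: 9 3-(triisopropylsilyloxy)-4βH,5βH-eudesma-2,8-dien-6-one (C7 epimers)
Conditions: Pd(OAc)2 (5 mol%), PPh3 (10 mol%), HCO2H, n-Bu3N, DMF, 60 °C
Reagents that add atoms: none
Why: Palladium-catalysed formate reduction of an alkenyl triflate: oxidative addition to zerovalent palladium, formate exchange, loss of CO2 to the palladium hydride and reductive elimination replace the C9 oxygen by hydrogen. The ketone and the silyl enol ether are inert under these conditions.

Step 6
Reactants: 9 3-(triisopropylsilyloxy)-4βH,5βH-eudesma-2,8-dien-6-one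
Product: 10 3-(triisopropylsilyloxy)-4βH,5αH-eudesma-2,7-dien-6-one (trans-fused)
Conditions: NaOMe (0.3 equiv), MeOH–THF, 0 °C → rt; AcOH quench
Reagents that add atoms: none
Why: Base-mediated alkene conjugation and α-epimerisation under thermodynamic control: the dienolate of 9 is reprotonated at C9, and reversible enolisation toward C5 should funnel the ring fusion to the trans-decalin, where the 4α-methyl is equatorial and the angular methyl has only one syn-axial hydrogen (6-oxo steroids likewise prefer the trans A/B fusion). C5 is the only stereocentre set; C7 becomes trigonal.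

Step 7
Reactants: 10 3-(triisopropylsilyloxy)-4βH,5αH-eudesma-2,7-dien-6-one
Product: 11 3-(triisopropylsilyloxy)-4βH,5αH,7αH-eudesm-2-en-6-one
Conditions: H2 (1 atm), 10% Pd/C, EtOAc, rt
Reagents that add atoms: none
Why: Heterogeneous hydrogenation of the conjugated alkene from the α face, anti to the axial 10β-methyl, should put hydrogen on C7α and leave the isopropyl group β (equatorial), which is also the more stable epimer next to the ketone. The hindered triisopropylsilyl enol ether is expected to react much more slowly.

Step 8
Reactants: 11 3-(triisopropylsilyloxy)-4βH,5αH,7αH-eudesm-2-en-6-one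
Product: 12 3-(triisopropylsilyloxy)-4βH,5αH,7αH-eudesm-2-en-6β-ol
Conditions: NaBH4, MeOH–THF, 0 °C → rt
Reagents that add atoms: none
Why: Borohydride reduction: the axial (β) trajectory at C6 is blocked by the syn-axial 10β-methyl, so hydride should add from the α face and give the axial 6β-alcohol, as in 6-oxo-5α-steroids.

Step 9
Reactants: 12 3-(triisopropylsilyloxy)-4βH,5αH,7αH-eudesm-2-en-6β-ol; 13 benzoyl chloride
Product: 14 3-(triisopropylsilyloxy)-4βH,5αH,7αH-eudesm-2-en-6β-yl benzoate
Conditions: 4-(dimethylamino)pyridine (1 equiv), pyridine, 60 °C
Reagents that add atoms: benzoyl chloride, O=C(Cl)c1ccccc1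
Why: Nucleophilic-catalysed acylation through the N-benzoylpyridinium ion, which is reactive enough for a hindered axial secondary alcohol; C6 is not touched at carbon and the silyl enol ether is stable in the basic medium.

Step 10
Reactants: 14 3-(triisopropylsilyloxy)-4βH,5αH,7αH-eudesm-2-en-6β-yl benzoate
Product: 15 3-oxo-4βH,5αH,7αH-eudesman-6β-yl benzoate
Conditions: n-Bu4NF, AcOH, THF, 0 °C
Reagents that add atoms: none
Why: Fluoride-mediated cleavage of the silyl enol ether; the enolate is protonated at C2 by AcOH, so C4 keeps its equatorial α-methyl, the stable configuration in the trans-decalin. Buffered fluoride should leave the benzoate alone.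

Step 11
Reactants: 15 3-oxo-4βH,5αH,7αH-eudesman-6β-yl benzoate
Product: 16 3α-hydroxy-4βH,5αH,7αH-eudesman-6β-yl benzoate
Conditions: LiBH(s-Bu)3, THF, −78 °C; aqueous quench
Reagents that add atoms: none
Why: Hindered trialkylborohydride reduction: equatorial attack on the unhindered C3 ketone gives the axial 3α-alcohol, cis to the 4α-methyl, as for 3-oxo-5α-steroids. The hindered benzoate should survive at −78 °C.

Step 12
Reactants: 16 3α-hydroxy-4βH,5αH,7αH-eudesman-6β-yl benzoate
Product: 18 5αH,7αH-eudesm-3-en-6β-yl benzoate, via 3α-dichlorophosphate ester 17 (not isolated)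
Conditions: POCl3, pyridine, 0 → 50 °C
Reagents that add atoms: phosphoryl chloride, O=P(Cl)(Cl)Cl (atoms kept in 17 only)
Why: Dehydration through the dichlorophosphate by anti-periplanar E2: the axial 3α-leaving group has trans-diaxial hydrogens at C2β and C4β, and loss of 4β-H gives the trisubstituted (Saytzeff) alkene. The stereocentre C4 is removed here.

Step 13
Reactants: 18 5αH,7αH-eudesm-3-en-6β-yl benzoate
Product: 20 (3R,4R,5S,6R,7S,10S)-3α,4β-dihydroxy-5αH,7αH-eudesman-6β-yl benzoate, via 3α,4α-epoxide 19 (not isolated)
Conditions: dimethyldioxirane, acetone, 0 °C; then H2O, HClO4 (10 mol%), 0 °C → rt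
Reagents that add atoms: dimethyldioxirane, CC1(C)OO1; water, O
Why: Dioxirane epoxidation on the α face (the β face is shielded by the 10β-methyl and the 6β-benzoate), then acid-catalysed trans-diaxial opening (Fürst–Plattner) by water at the tertiary C4 with inversion, giving 3α-OH and 4β-OH with the 4α-methyl. A β-epoxide, if formed, would be expected to converge on the same diaxial diol by attack at C3.

## Compound list

1 | pent-1-en-3-one | CCC(=O)C=C | starting material
2 | triisopropylsilyl trifluoromethanesulfonate | CC(C)[Si](OS(=O)(=O)C(F)(F)F)(C(C)C)C(C)C | starting material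
3 | (Z)-3-(triisopropylsilyloxy)penta-1,3-diene | C=C/C(O[Si](C(C)C)(C(C)C)C(C)C)=C/C | intermediate
4 | thymoquinone (2-isopropyl-5-methyl-1,4-benzoquinone) | CC1=CC(=O)C(C(C)C)=CC1=O | starting material
5 | cis-fused endo adduct, 3-(triisopropylsilyloxy)-4βH,5βH-eudesma-2,7-diene-6,9-dione (4α-methyl, 10β-methyl) | CC(C)C1=CC(=O)[C@@]2(C)CC=C(O[Si](C(C)C)(C(C)C)C(C)C)[C@@H](C)[C@H]2C1=O | intermediate
6 | 3-(triisopropylsilyloxy)-4βH,5βH-eudesm-2-ene-6,9-dione (cis-fused, both C7 epimers) | CC(C)C1CC(=O)[C@@]2(C)CC=C(O[Si](C(C)C)(C(C)C)C(C)C)[C@@H](C)[C@H]2C1=O | intermediate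
7 | potassium 6-oxo-3-(triisopropylsilyloxy)-4βH,5βH-eudesma-2,8-dien-9-olate | CC(C)C1C=C([O-])[C@@]2(C)CC=C(O[Si](C(C)C)(C(C)C)C(C)C)[C@@H](C)[C@H]2C1=O.[K+] | intermediate (not isolated)
8 | 6-oxo-3-(triisopropylsilyloxy)-4βH,5βH-eudesma-2,8-dien-9-yl trifluoromethanesulfonate (both C7 epimers) | CC(C)C1C=C(OS(=O)(=O)C(F)(F)F)[C@@]2(C)CC=C(O[Si](C(C)C)(C(C)C)C(C)C)[C@@H](C)[C@H]2C1=O | intermediate
9 | 3-(triisopropylsilyloxy)-4βH,5βH-eudesma-2,8-dien-6-one (cis-fused, both C7 epimers) | CC(C)C1C=C[C@@]2(C)CC=C(O[Si](C(C)C)(C(C)C)C(C)C)[C@@H](C)[C@H]2C1=O | intermediate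
10 | 3-(triisopropylsilyloxy)-4βH,5αH-eudesma-2,7-dien-6-one (trans-fused) | CC(C)C1=CC[C@@]2(C)CC=C(O[Si](C(C)C)(C(C)C)C(C)C)[C@@H](C)[C@@H]2C1=O | intermediate
11 | 3-(triisopropylsilyloxy)-4βH,5αH,7αH-eudesm-2-en-6-one | CC(C)[C@@H]1CC[C@@]2(C)CC=C(O[Si](C(C)C)(C(C)C)C(C)C)[C@@H](C)[C@@H]2C1=O | intermediate
12 | 3-(triisopropylsilyloxy)-4βH,5αH,7αH-eudesm-2-en-6β-ol | CC(C)[C@@H]1CC[C@@]2(C)CC=C(O[Si](C(C)C)(C(C)C)C(C)C)[C@@H](C)[C@@H]2[C@@H]1O | intermediate
13 | benzoyl chloride | O=C(Cl)c1ccccc1 | starting material
14 | 3-(triisopropylsilyloxy)-4βH,5αH,7αH-eudesm-2-en-6β-yl benzoate | CC(C)[C@@H]1CC[C@@]2(C)CC=C(O[Si](C(C)C)(C(C)C)C(C)C)[C@@H](C)[C@@H]2[C@@H]1OC(=O)c1ccccc1 | intermediate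
15 | 3-oxo-4βH,5αH,7αH-eudesman-6β-yl benzoate | CC(C)[C@@H]1CC[C@@]2(C)CCC(=O)[C@@H](C)[C@@H]2[C@@H]1OC(=O)c1ccccc1 | intermediate
16 | 3α-hydroxy-4βH,5αH,7αH-eudesman-6β-yl benzoate | CC(C)[C@@H]1CC[C@@]2(C)CC[C@@H](O)[C@@H](C)[C@@H]2[C@@H]1OC(=O)c1ccccc1 | intermediate
17 | 3α-(dichlorophosphoryloxy)-4βH,5αH,7αH-eudesman-6β-yl benzoate | CC(C)[C@@H]1CC[C@@]2(C)CC[C@@H](OP(=O)(Cl)Cl)[C@@H](C)[C@@H]2[C@@H]1OC(=O)c1ccccc1 | intermediate (not isolated)
18 | 5αH,7αH-eudesm-3-en-6β-yl benzoate | CC(C)[C@@H]1CC[C@@]2(C)CCC=C(C)[C@@H]2[C@@H]1OC(=O)c1ccccc1 | intermediate
19 | 3α,4α-epoxy-5αH,7αH-eudesman-6β-yl benzoate (4β-methyl) | CC(C)[C@@H]1CC[C@@]2(C)CC[C@H]3O[C@@]3(C)[C@@H]2[C@@H]1OC(=O)c1ccccc1 | intermediate (not isolated)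
20 | (3R,4R,5S,6R,7S,10S)-3α,4β-dihydroxy-5αH,7αH-eudesman-6β-yl benzoate (CNP0187831.1) | CC(C)[C@@H]1CC[C@@]2(C)CC[C@@H](O)[C@](C)(O)[C@@H]2[C@@H]1OC(=O)c1ccccc1 | target

## Step count and least certain steps

Total: 13 steps. Longest linear sequence: 13 steps (1 → 3 → 5 → … → 20); 4 and 13 are used as bought.

Step 2 (key step). The most likely failure is loss of orientational or site control. The two quinone carbonyls are close in basicity and each has one unhindered lone pair, so activation through the C6 carbonyl could send C4 to C10 or move the cycloaddition to the isopropyl-bearing alkene. Facial discrimination may also drop, because the reacting alkene lies anti to the bound lone pair. The fallback enforces the outcome by structure and sets out from 3, with a different dienophile.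
- Carvacrol F1 would be oxidised with PhI(OAc)2 in MeOH to the quinone monoketal 4,4-dimethoxy-5-isopropyl-2-methylcyclohexa-2,5-dien-1-one F2.
- In F2 only the C9 carbonyl remains, and the β-carbon of the isopropyl alkene is blocked by the ketal carbon.
- Cycloaddition of F2 with 3 under the same catalyst at higher temperature should give the ketal adduct F3.
- Mild hydrolysis of F3 (oxalic acid on wet silica gel, CH2Cl2) returns to the route at 5.

Step 6. The equilibrium may not lie far enough on the trans side, or methoxide may add to the enone or cleave the silyl enol ether during the long exposure needed for the hindered C5 hydrogen. The fallback replaces thermodynamic by kinetic control and sets out from 9.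
- DBU in toluene would only conjugate the alkene, giving the cis-fused enone F4.
- LiN(i-Pr)2 in THF at −78 °C would remove the C5 hydrogen to give the cross-conjugated lithium dienolate F5.
- Protonation with AcOH at −78 °C, axial and anti to the neighbouring angular methyl, should deliver 5α-H and return to the route at 10.

Step 12. The base may abstract the more accessible 2β-hydrogen instead of 4β-H, which sits between the 10β-methyl and the 6β-benzoate; this would give the 2-ene. Chloride substitution at C3 is a second concern. The fallback avoids an external base and sets out from 15.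
- Condensation with 4-methylbenzenesulfonohydrazide would give the tosylhydrazone F6.
- Its sodium salt (NaH), heated in toluene or diglyme under aprotic Bamford–Stevens conditions, would give the C3 carbene.
- Intramolecular 1,2-shift of the axial tertiary 4β-hydrogen should form the 3,4-alkene and return to the route at 18.

Step 13. The tertiary C4 cation may lose a proton to give allylic alcohols. The syn-axial benzoate carbonyl may also take part in the opening and leave the acyl group on O4. The fallback makes that participation the deliberate pathway and sets out from 18.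
- Epoxide 19 would be isolated after buffered peracid epoxidation.
- HBF4·OEt2 in dry CH2Cl2 at −78 °C would open it from the β face through the benzoate carbonyl, giving the O4,O6-bridged 2-phenyl-1,3-dioxan-2-ylium tetrafluoroborate F7.
- Aqueous NaHCO3 would hydrolyse F7 through the ortho acid.
- Any 4-O-benzoyl isomer F8 formed would be equilibrated with catalytic TsOH in wet THF to the less hindered secondary ester, returning to the route at 20.

## Further compounds

F1 | step 2 | carvacrol (5-isopropyl-2-methylphenol) | Cc1ccc(C(C)C)cc1O
F2 | step 2 | 4,4-dimethoxy-5-isopropyl-2-methylcyclohexa-2,5-dien-1-one | CC1=CC(OC)(OC)C(C(C)C)=CC1=O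
F3 | step 2 | 6,6-dimethoxy-3-(triisopropylsilyloxy)-4βH,5βH-eudesma-2,7-dien-9-one (cis-fused ketal adduct) | CC(C)C1=CC(=O)[C@@]2(C)CC=C(O[Si](C(C)C)(C(C)C)C(C)C)[C@@H](C)[C@H]2C1(OC)OC
F4 | step 6 | 3-(triisopropylsilyloxy)-4βH,5βH-eudesma-2,7-dien-6-one (cis-fused) | CC(C)C1=CC[C@@]2(C)CC=C(O[Si](C(C)C)(C(C)C)C(C)C)[C@@H](C)[C@H]2C1=O
F5 | step 6 | lithium 3-(triisopropylsilyloxy)-4βH-eudesma-2,5,7-trien-6-olate | CC(C)C1=CC[C@@]2(C)CC=C(O[Si](C(C)C)(C(C)C)C(C)C)[C@@H](C)C2=C1[O-].[Li+]
F6 | step 12 | 3-(4-methylbenzenesulfonylhydrazono)-4βH,5αH,7αH-eudesman-6β-yl benzoate | CC(C)[C@@H]1CC[C@@]2(C)CCC(=NNS(=O)(=O)c3ccc(C)cc3)[C@@H](C)[C@@H]2[C@@H]1OC(=O)c1ccccc1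
F7 | step 13 | O4,O6-bridged 2-phenyl-1,3-dioxan-2-ylium tetrafluoroborate of the 3α-hydroxy-4β,6β-dioxy eudesmane | CC(C)[C@@H]1CC[C@@]2(C)CC[C@@H](O)[C@](C)(O3)[C@@H]2[C@@H]1O[C+]3c1ccccc1.F[B-](F)(F)F
F8 | step 13 | 3α,6β-dihydroxy-5αH,7αH-eudesman-4β-yl benzoate | CC(C)[C@@H]1CC[C@@]2(C)CC[C@@H](O)[C@](C)(OC(=O)c3ccccc3)[C@@H]2[C@@H]1O
A1 | alternative 1 | copper bis(trifluoromethanesulfonate) | [Cu+2].[O-]S(=O)(=O)C(F)(F)F.[O-]S(=O)(=O)C(F)(F)F
A2 | alternative 1 | trimethylaluminium | C[Al](C)C
A3 | alternative 1 | 3-allylcyclohex-2-en-1-one | C=CCC1=CC(=O)CCC1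
A4 | alternative 1 | 2-isopropylacrolein (3-methyl-2-methylidenebutanal) | CC(C)C(=C)C=O
A5 | alternative 1 | aldol adduct, 3-allyl-2-(1-hydroxy-3-methyl-2-methylidenebutyl)-3-methylcyclohexan-1-one | C=CC[C@@]1(C)CCCC(=O)[C@@H]1[C@H](O)C(=C)C(C)C
A6 | alternative 1 | 6β-hydroxy-5αH-15-noreudesm-7-en-4-one | CC(C)C1=CC[C@@]2(C)CCCC(=O)[C@@H]2[C@@H]1O
A7 | alternative 2 | dimethylaluminium chloride | C[Al](C)Cl
A8 | alternative 2 | (2E,8E)-7-(tert-butyldimethylsilyloxy)-6-isopropyl-3,9-dimethylundeca-2,8,10-trienal | O=C/C=C(\C)CC[C@@H](C(C)C)[C@@H](O[Si](C)(C)C(C)(C)C)/C=C(\C)C=C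
A9 | alternative 2 | 6β-(tert-butyldimethylsilyloxy)-5αH,7αH-eudesm-3-ene-1β-carbaldehyde | CC(C)[C@@H]1CC[C@@]2(C)[C@H](C=O)CC=C(C)[C@@H]2[C@@H]1O[Si](C)(C)C(C)(C)C
A10 | alternative 3 | zinc dibromide | [Zn+2].[Br-].[Br-]
A11 | alternative 3 | 2,6-dimethyl-6-(4-methylpent-3-en-1-yl)cyclohex-2-ene-1-carbaldehyde (formyl cis to the ring methyl on C6) | CC(C)=CCC[C@@]1(C)CCC=C(C)[C@@H]1C=O
A12 | alternative 3 | 5αH,7αH-eudesma-3,11-dien-6α-ol | CC(=C)[C@@H]1CC[C@@]2(C)CCC=C(C)[C@@H]2[C@H]1O
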